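Atoms are numbered as they appear in the target SMILES. In ring C (C11, C13, C15, C17, C19, C26, C28), carbonyl C15 is bonded to fusion carbon C17. C26, which carries methyl C27, is bonded to the other fusion carbon C19. C15 and C26 can therefore be read as former neighbours in a 2-methylcyclopentane-1,3-dione that the C=C of ring D has pushed apart. A de Mayo sequence exploits this. Enol acetate 2 and the S-configured enol ether 6 (TBS on the enol oxygen, TES on C21–O) photocycloadd to form C15–C17 and C19–C26. Retro-aldol scission of C15–C26 then delivers rings C and D with C17, C19 and C26 in one operation. Pyranone 18 enters late by Michael–hemiketalisation.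

Key step: step 5

Convention: the top face of ring C is the face that carries the C17 oxygen, and the bottom face is the opposite one.
Assumption: C11 and C28 (and, more slowly, C13) can equilibrate through the ring-opened keto form of the hemiketal, so the natural configuration at these centres is taken as the thermodynamically preferred one; C13 is nevertheless set kinetically in step 7.

Step 1
Reactants: 1 2-methylcyclopentane-1,3-dione
Product: 2 3-acetoxy-2-methylcyclopent-2-en-1-one
Conditions: isopropenyl acetate, TsOH·H2O (cat.), reflux, acetone distilled off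
Reagents that add atoms: isopropenyl acetate CC(=C)OC(C)=O
Why: Acid-catalysed enol acetylation by acyl transfer from an enol ester; the symmetrical, fully enolised dione can give only one enol acetate, and removal of acetone drives the exchange.

Step 2
Reactants: 3 2,2-dimethylcyclopentane-1,3-dione
Product: 4 (S)-3-hydroxy-2,2-dimethylcyclopentan-1-one
Conditions: S-selective ketoreductase, NADP+ (cat.), iPrOH, KH2PO4/K2HPO4 buffer pH 7, 30 °C
Reagents that add atoms: none
Why: Enzymatic desymmetrising mono-reduction of a prochiral 2,2-disubstituted cyclopentane-1,3-dione, in the same sense as the classical baker's yeast reduction of this dione; hydride delivery to one enantiotopic carbonyl face sets C21 as S.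

Step 3
Reactants: 4 (S)-3-hydroxy-2,2-dimethylcyclopentan-1-one
Product: 5 (S)-2,2-dimethyl-3-(triethylsilyloxy)cyclopentan-1-one
Conditions: TESCl, imidazole, CH2Cl2, 0 °C → rt
Reagents that add atoms: chlorotriethylsilane CC[Si](Cl)(CC)CC
Why: Standard silyl ether formation; TES is chosen because it can later be removed from C21–O beside TBS ethers, and its bulk next to the gem-dimethyl carbon shields one face of ring D.

Step 4
Reactants: 5 (S)-2,2-dimethyl-3-(triethylsilyloxy)cyclopentan-1-one
Product: 6 (S)-1-(tert-butyldimethylsilyloxy)-5,5-dimethyl-4-(triethylsilyloxy)cyclopent-1-ene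
Conditions: TBSOTf, Et3N, CH2Cl2, 0 °C
Reagents that add atoms: tert-butyldimethylsilyl triflate CC(C)(C)[Si](C)(C)OS(=O)(=O)C(F)(F)F
Why: Soft enolisation–silylation with a silyl triflate and an amine; C23 is quaternary, so only the C17=C19 enol ether can form, and C21 is not touched.

Step 5
Reactants: 2 3-acetoxy-2-methylcyclopent-2-en-1-one; 6 (S)-1-(tert-butyldimethylsilyloxy)-5,5-dimethyl-4-(triethylsilyloxy)cyclopent-1-ene
Product: 8 (1R,6S,7R,9S)-1-(tert-butyldimethylsilyloxy)-6,10,10-trimethyl-9-(triethylsilyloxy)bicyclo[5.3.0]decane-2,5-dione (ketones C15 and C28; cis fusion; C17–O, C19–H and C21–O on top; C27 methyl on the bottom), via cyclobutane photoadduct 7 (not isolated)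
Conditions: 2 (excess, in portions), hν (medium-pressure Hg lamp, Pyrex, λ > 290 nm), degassed CH2Cl2, −20 °C; concentrate; K2CO3 (cat.), MeOH, 0 °C → rt
Reagents that add atoms: none
Why: Excitation of 2 and intersystem crossing give the triplet enone, which adds stepwise through a 1,4-biradical to the electron-rich C17=C19 bond of 6, and base-catalysed methanolysis of the tertiary acetate in 7 then frees a cyclobutanolate that undergoes strain-driven retro-aldol cleavage of C15–C26 to ketone C15 and the C28 enolate. This is the de Mayo reaction of cyclic 1,3-dione enol esters with cycloalkenes, and [2+2] photocycloaddition of enones to silyl enol ethers is likewise established. The cyclobutane closes by recombination of the biradical (formal [2+2]), whereas ring C is not formed by a cyclisation but emerges when the bond shared by the four- and five-membered rings breaks, a two-carbon ring expansion that leaves ring D intact. C17 and C19 must be cis because both new bonds reach one face of a cyclopentene, and that face should be the one opposite the C21 OTES group, so the S carbinol fixes the absolute sense, while C26 is protonated reversibly beside ketone C28 and should settle with its methyl group anti to the C17 OTBS group. The step needs head-to-tail orientation, which the siloxy donor on C17 secures by pairing this carbon with the enone β-carbon C15, and it needs cross-addition to outrun enone dimerisation, which the tetrasubstituted C=C of 2 resists. Both silyl ethers tolerate catalytic K2CO3 in MeOH.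

Step 6
Reactants: 8 hydroazulene-dione
Product: 9 5-methylene ketone (C28=C29H2; C15 the only ketone; other centres as in 8)
Conditions: Ph3PCH3Br, KOtBu (ylide 1.2 equiv), THF, 0 °C → rt
Reagents that add atoms: methyltriphenylphosphonium bromide C[P+](c1ccccc1)(c1ccccc1)c1ccccc1.[Br-]
Why: Wittig methylenation; C28 lies between a CH2 and a methine, whereas C15 is shielded by fully substituted C17 with its OTBS group and the adjacent gem-dimethyl carbon, so a limited amount of ylide should react at C28 only and leave a single ketone for the next enolisation.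

Step 7
Reactants: 9 5-methylene ketone
Product: 11 C13 alcohol (C13–OH on the bottom face and anti to C17–OTBS), via potassium enolate 10 (not isolated)
Conditions: KN(SiMe3)2, THF, −78 °C; 2-(phenylsulfonyl)-3-phenyloxaziridine, −78 °C; aq. NH4Cl
Reagents that add atoms: 2-(phenylsulfonyl)-3-phenyloxaziridine O=S(=O)(c1ccccc1)N1OC1c1ccccc1
Why: Davis oxidation of the only possible enolate (C17 bears no hydrogen); the oxaziridine should reach C13 from the bottom face, opposite the pseudo-axial C17 OTBS group that lies 1,3 to C13, which places C13–O as in the target.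

Step 8
Reactants: 11 C13 alcohol
Product: 12 C13 TBS ether
Conditions: TBSOTf, 2,6-lutidine, CH2Cl2, −78 → 0 °C
Reagents that add atoms: tert-butyldimethylsilyl triflate CC(C)(C)[Si](C)(C)OS(=O)(=O)C(F)(F)F
Why: Silyl triflate silylation of a hindered secondary alcohol under a weak, hindered base that should not enolise ketone C15, so C13 keeps its configuration.

Step 9
Reactants: 12 C13 TBS ether
Product: 13 C21 alcohol (TES removed; both TBS ethers kept)
Conditions: PPTS (cat.), MeOH, 0 °C → rt
Reagents that add atoms: none
Why: Acid-catalysed solvolysis discriminates silyl ethers by size, so the TES ether at C21 should cleave well before the secondary C13 and tertiary C17 TBS ethers.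

Step 10
Reactants: 13 C21 alcohol
Product: 15 ring D enone (C19=C20–C21=O), via C21 ketone 14 (not isolated)
Conditions: IBX (excess), DMSO–fluorobenzene, rt → 70 °C
Reagents that add atoms: none
Why: IBX oxidation of the carbinol followed by IBX dehydrogenation of the ketone through its enol; C23 is quaternary, so 14 can enolise only toward C20, while the sole α-hydrogen of ketone C15 sits on tertiary C13 beneath an OTBS group and should react far more slowly.

Step 11
Reactants: 15 ring D enone
Product: 16 C11 allylic alcohol (C11–OH expected on top and trans to C13–OTBS; either epimer serves)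
Conditions: SeO2 (cat.), tBuOOH, CH2Cl2, 0 °C → rt
Reagents that add atoms: tert-butyl hydroperoxide CC(C)(C)OO; selenium dioxide O=[Se]=O (relays the oxygen)
Why: Riley-type allylic hydroxylation (ene reaction then [2,3]-sigmatropic shift) of an exocyclic methylene group, which in ring systems normally oxidises the ring CH2 (C11) rather than the substituted methine (C26–H, held near the planes of both neighbouring C=C bonds by allylic strain); the new C11 centre is erased in step 12.

Step 12
Reactants: 16 C11 allylic alcohol
Product: 17 exo-methylene ketone (C29H2=C28–C11=O; bis-enone)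
Conditions: Dess–Martin periodinane, CH2Cl2, 0 °C → rt; used directly
Reagents that add atoms: none
Why: Dess–Martin oxidation works without base or strong acid, so the exo-methylene group should not migrate into the ring and C13 and C26 should not epimerise.

Step 13
Reactants: 17 exo-methylene ketone; 18 4-hydroxy-5,6-dimethyl-2H-pyran-2-one
Product: 20 bis-TBS ether of the target (rings A–D complete), via open-chain Michael adduct 19 (not isolated)
Conditions: Et3N (cat.), CH2Cl2, rt
Reagents that add atoms: none
Why: Michael addition of the vinylogous acid through its C3 carbon to unhindered C29 (the ring D enone has a fully substituted β-carbon), then hemiketalisation of the 4-OH onto C11, as in 4-hydroxycoumarin–enone adducts; C28 is set under thermodynamic control with C29 equatorial and trans to the C27 methyl, and C11 takes the axial, anomerically favoured OH of a trans-fused ring B.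

Step 14
Reactants: 20 bis-TBS ether of the target
Product: 21 CNP0525404.1 (C11 S; C13 R; C17 R; C26 R; C28 R)
Conditions: HF·pyridine, THF, 0 °C → rt (plastic vessel)
Reagents that add atoms: none
Why: Fluoride desilylation under weakly acidic conditions frees C13–OH and C17–OH while avoiding the base-induced retro-aldol (C17–C23), α-ketol shift and retro-Michael pathways, and the hemiketal can relax to its preferred C11 configuration.

Compound list
1 | 2-methylcyclopentane-1,3-dione | CC1C(=O)CCC1=O | starting material
2 | 3-acetoxy-2-methylcyclopent-2-en-1-one | CC(=O)OC1=C(C)C(=O)CC1 | intermediate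
3 | 2,2-dimethylcyclopentane-1,3-dione | CC1(C)C(=O)CCC1=O | starting material
4 | (S)-3-hydroxy-2,2-dimethylcyclopentan-1-one | CC1(C)C(=O)CC[C@@H]1O | intermediate
5 | (S)-2,2-dimethyl-3-(triethylsilyloxy)cyclopentan-1-one | CC1(C)C(=O)CC[C@@H]1O[Si](CC)(CC)CC | intermediate
6 | (S)-1-(tert-butyldimethylsilyloxy)-5,5-dimethyl-4-(triethylsilyloxy)cyclopent-1-ene | CC1(C)C(O[Si](C)(C)C(C)(C)C)=CC[C@@H]1O[Si](CC)(CC)CC | intermediate
7 | cis-anti-cis cyclobutane photoadduct (C15 OAc, C17 OTBS, C26 methyl, C28 ketone, C21 OTES) | CC(=O)O[C@@]12CCC(=O)[C@]1(C)[C@H]1C[C@H](O[Si](CC)(CC)CC)C(C)(C)[C@@]21O[Si](C)(C)C(C)(C)C | intermediate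
8 | (1R,6S,7R,9S)-1-(tert-butyldimethylsilyloxy)-6,10,10-trimethyl-9-(triethylsilyloxy)bicyclo[5.3.0]decane-2,5-dione | O=C1CCC(=O)[C@@]2(O[Si](C)(C)C(C)(C)C)[C@H](C[C@H](O[Si](CC)(CC)CC)C2(C)C)[C@@H]1C | intermediate
9 | 5-methylene analogue of 8 (C28=CH2, ketone C15) | C=C1CCC(=O)[C@@]2(O[Si](C)(C)C(C)(C)C)[C@H](C[C@H](O[Si](CC)(CC)CC)C2(C)C)[C@@H]1C | intermediate
10 | potassium C13=C15 enolate of 9 | C=C1CC=C([O-])[C@@]2(O[Si](C)(C)C(C)(C)C)[C@H](C[C@H](O[Si](CC)(CC)CC)C2(C)C)[C@@H]1C.[K+] | intermediate
11 | C13 alcohol (OH on the bottom face) | C=C1C[C@H](O)C(=O)[C@@]2(O[Si](C)(C)C(C)(C)C)[C@H](C[C@H](O[Si](CC)(CC)CC)C2(C)C)[C@@H]1C | intermediate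
12 | C13 TBS ether | C=C1C[C@H](O[Si](C)(C)C(C)(C)C)C(=O)[C@@]2(O[Si](C)(C)C(C)(C)C)[C@H](C[C@H](O[Si](CC)(CC)CC)C2(C)C)[C@@H]1C | intermediate
13 | C21 alcohol | C=C1C[C@H](O[Si](C)(C)C(C)(C)C)C(=O)[C@@]2(O[Si](C)(C)C(C)(C)C)[C@H](C[C@H](O)C2(C)C)[C@@H]1C | intermediate
14 | C21 ketone (ring D saturated) | C=C1C[C@H](O[Si](C)(C)C(C)(C)C)C(=O)[C@@]2(O[Si](C)(C)C(C)(C)C)[C@H](CC(=O)C2(C)C)[C@@H]1C | intermediate
15 | ring D enone (C19=C20–C21=O) | C=C1C[C@H](O[Si](C)(C)C(C)(C)C)C(=O)[C@@]2(O[Si](C)(C)C(C)(C)C)C(=CC(=O)C2(C)C)[C@@H]1C | intermediate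
16 | C11 allylic alcohol (OH drawn on top) | C=C1[C@@H](O)[C@H](O[Si](C)(C)C(C)(C)C)C(=O)[C@@]2(O[Si](C)(C)C(C)(C)C)C(=CC(=O)C2(C)C)[C@@H]1C | intermediate
17 | exo-methylene ketone (C11, C15 and C21 ketones) | C=C1C(=O)[C@H](O[Si](C)(C)C(C)(C)C)C(=O)[C@@]2(O[Si](C)(C)C(C)(C)C)C(=CC(=O)C2(C)C)[C@@H]1C | intermediate
18 | 4-hydroxy-5,6-dimethyl-2H-pyran-2-one | Cc1oc(=O)cc(O)c1C | starting material
19 | open-chain Michael adduct (pyranone C3–C29H2–C28H, ketone C11) | Cc1oc(=O)c(C[C@H]2C(=O)[C@H](O[Si](C)(C)C(C)(C)C)C(=O)[C@@]3(O[Si](C)(C)C(C)(C)C)C(=CC(=O)C3(C)C)[C@@H]2C)c(O)c1C | intermediate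
20 | C13,C17-bis-TBS ether of the target | Cc1oc(=O)c2c(c1C)O[C@]1(O)[C@H](O[Si](C)(C)C(C)(C)C)C(=O)[C@@]3(O[Si](C)(C)C(C)(C)C)C(=CC(=O)C3(C)C)[C@H](C)[C@H]1C2 | intermediate
21 | CNP0525404.1 | Cc1oc(=O)c2c(c1C)O[C@]1(O)[C@H](O)C(=O)[C@@]3(O)C(=CC(=O)C3(C)C)[C@H](C)[C@H]1C2 | target

Total step count: 14. Longest linear sequence: 13 (steps 2–14, from 3).

Steps most likely to fail

Step 5. The adduct carries fully substituted C23, C17, C15 and C26 in a row, so the triplet enone may relax or dimerise faster than it bonds to the hindered enol ether. Face discrimination by the remote C21 substituent may also be incomplete. The fallback sets out from 6 and returns at 8, and it moves the introduction of methyl C27 to after the ring expansion.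
- Commercial cyclopentane-1,3-dione is acetylated as in step 1 to 3-acetoxycyclopent-2-en-1-one F1, whose trisubstituted C=C is far less crowded.
- Irradiation of F1 with 6 under the conditions of step 5 should give the nor-methyl photoadduct F2, which is isolated.
- LiOMe in THF–DMPU at −40 °C removes the acetate without a proton source, and the retro-aldol releases the nor-methyl lithium enolate F3 with its C=C fixed between C26 and C28.
- MeI alkylates C26 in the same flask, and brief K2CO3/MeOH equilibration of C26 leads to 8.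

Step 11. Hydrogen abstraction may occur at the doubly allylic C26–H instead of C11–H, or the ene reaction may stall next to the bulky C13 OTBS group. The fallback sets out from 8 and returns at 17, and it replaces allylic C–H oxidation by enolate oxidation before the methylene group exists. Its residual risk is competing deprotonation at C13.
- LiN(iPr)2 (one equivalent, THF, −78 °C) should deprotonate the more accessible ketone C28 on its CH2 side to give lithium enolate F4.
- The oxaziridine of step 7 then gives C11 alcohol F5.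
- TESOTf/2,6-lutidine gives C11,C21-bis-TES ether F6, and Wittig methylenation as in step 6 gives methylene ketone F7.
- KN(SiMe3)2 forms potassium enolate F8, and Davis oxidation gives C13 alcohol F9, with approach anti to both the C11 OTES and the C17 OTBS groups.
- TBSOTf gives C13 TBS ether F10, and PPTS/MeOH removes both TES groups to give diol F11.
- Excess IBX oxidises both carbinols to saturated triketone F12 and then dehydrogenates ring D to 17.

Step 7. Facial selectivity in the approach of the oxaziridine to the flexible seven-membered enolate may be poor. The fallback sets out from 9 and returns at 11, and it corrects C13 by substitution rather than by facial control.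
- Top-face attack gives the C13 epimer F13.
- A Mitsunobu reaction (PPh3, DIAD, 4-nitrobenzoic acid, toluene) inverts C13 by SN2 displacement to give 4-nitrobenzoate F14.
- K2CO3/MeOH methanolysis of F14 returns 11.

Further compounds
F1 | step 5 | 3-acetoxycyclopent-2-en-1-one | CC(=O)OC1=CC(=O)CC1
F2 | step 5 | nor-methyl cyclobutane photoadduct (C26–H) | CC(=O)O[C@@]12CCC(=O)[C@@H]1[C@H]1C[C@H](O[Si](CC)(CC)CC)C(C)(C)[C@@]21O[Si](C)(C)C(C)(C)C
F3 | step 5 | nor-methyl lithium C26=C28 enolate | [Li+].[O-]C1=C[C@H]2C[C@H](O[Si](CC)(CC)CC)C(C)(C)[C@@]2(O[Si](C)(C)C(C)(C)C)C(=O)CC1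
F4 | step 11 | lithium C11=C28 enolate of 8 | [Li+].[O-]C1=CCC(=O)[C@@]2(O[Si](C)(C)C(C)(C)C)[C@H](C[C@H](O[Si](CC)(CC)CC)C2(C)C)[C@@H]1C
F5 | step 11 | C11 alcohol of 8 | O=C1[C@@H](O)CC(=O)[C@@]2(O[Si](C)(C)C(C)(C)C)[C@H](C[C@H](O[Si](CC)(CC)CC)C2(C)C)[C@@H]1C
F6 | step 11 | C11,C21-bis-TES ether | O=C1[C@@H](O[Si](CC)(CC)CC)CC(=O)[C@@]2(O[Si](C)(C)C(C)(C)C)[C@H](C[C@H](O[Si](CC)(CC)CC)C2(C)C)[C@@H]1C
F7 | step 11 | methylene ketone with C11 OTES | C=C1[C@@H](O[Si](CC)(CC)CC)CC(=O)[C@@]2(O[Si](C)(C)C(C)(C)C)[C@H](C[C@H](O[Si](CC)(CC)CC)C2(C)C)[C@@H]1C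
F8 | step 11 | potassium C13=C15 enolate of F7 | [K+].C=C1[C@@H](O[Si](CC)(CC)CC)C=C([O-])[C@@]2(O[Si](C)(C)C(C)(C)C)[C@H](C[C@H](O[Si](CC)(CC)CC)C2(C)C)[C@@H]1C
F9 | step 11 | C13 alcohol with C11 OTES | C=C1[C@@H](O[Si](CC)(CC)CC)[C@H](O)C(=O)[C@@]2(O[Si](C)(C)C(C)(C)C)[C@H](C[C@H](O[Si](CC)(CC)CC)C2(C)C)[C@@H]1C
F10 | step 11 | C13 TBS ether with C11 and C21 OTES | C=C1[C@@H](O[Si](CC)(CC)CC)[C@H](O[Si](C)(C)C(C)(C)C)C(=O)[C@@]2(O[Si](C)(C)C(C)(C)C)[C@H](C[C@H](O[Si](CC)(CC)CC)C2(C)C)[C@@H]1C
F11 | step 11 | C11,C21-diol | C=C1[C@@H](O)[C@H](O[Si](C)(C)C(C)(C)C)C(=O)[C@@]2(O[Si](C)(C)C(C)(C)C)[C@H](C[C@H](O)C2(C)C)[C@@H]1C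
F12 | step 11 | saturated triketone (C11, C15, C21) | C=C1C(=O)[C@H](O[Si](C)(C)C(C)(C)C)C(=O)[C@@]2(O[Si](C)(C)C(C)(C)C)[C@H](CC(=O)C2(C)C)[C@@H]1C
F13 | step 7 | C13 epimer of 11 | C=C1C[C@@H](O)C(=O)[C@@]2(O[Si](C)(C)C(C)(C)C)[C@H](C[C@H](O[Si](CC)(CC)CC)C2(C)C)[C@@H]1C
F14 | step 7 | C13 4-nitrobenzoate with the configuration of 11 | C=C1C[C@H](OC(=O)c3ccc(cc3)[N+](=O)[O-])C(=O)[C@@]2(O[Si](C)(C)C(C)(C)C)[C@H](C[C@H](O[Si](CC)(CC)CC)C2(C)C)[C@@H]1C
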